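## The problem

The target is a 40-carbon carotenoid. Two 2,4,5,6,7,7a-hexahydrobenzofuran (5,8-furanoid) end groups are joined through C8 and C8' by an all-E heptaene (C9 to C9') with four methyl branches. It has five stereocentres in two remote sets. On the unhydroxylated end, C5' (R) and C8' (S) place the C5' methyl and the chain cis on the dihydrofuran. On the hydroxylated end, C3 (R), C5 (S) and C8 (S) place methyl and chain trans, with the hydroxyl trans to the ring oxygen. The two sets are separated by the whole polyene and cannot control each other, so each end must be made enantiopure on its own. Within one end, C5 can fix C8 only through a stereospecific reaction, because the two faces of a planar C8 differ merely by a methyl versus a ring methylene at C5, and C3 is too far away to help. C8 and C8' are doubly allylic ether carbons that acid ionises and epimerises, and the polyene is sensitive to acid, light and oxygen; the rings therefore belong at the 15-carbon stage and the late steps must be neutral or basic. The feature that opens the left end is that its ring oxygen bridges C5' and C8' across the C6'=C7' double bond. These are the termini of the s-cis diene C5'=C6'–C7'=C8' of a β-ionone ring, so the dihydrofuran is one oxygen short of the 1,2-dioxine that singlet oxygen forms there, and the cis arrangement equals the trans dioxine after one inversion at C8'.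

## Retrosynthesis

**Chain assembly.** Target 29 is traced to its silyl ether 28, and the heptaene is cut at C11=C12 and C11'=C12'. This gives the 15-carbon phosphonium salts 27 (right) and 10 (left) and the commercial 10-carbon dialdehyde 11; in the forward sense 10 and 11 give the 25-carbon aldehyde 12, which then takes up 27. A cut at C15=C15' would need two different 20-carbon halves, each three steps longer. Cuts at the trisubstituted C9=C10 or C13=C14 bonds would give poor geometric control. The chosen cut keeps both ring-bearing pieces small enough for their stereochemical purity to be checked by chromatography, and exposes the doubly allylic ethers only to base. The forward reactions must stop at mono-condensation on 11 and must end with E geometry, which thermal equilibration supplies.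

**Left salt to left ester.** Salt 10 comes from allylic alcohol 8 and this from ester 7 by functional group changes only. The ester is kept as the C11' oxidation level because it deactivates the C9'=C10' bond towards singlet oxygen and towards ionisation at C8' in the steps before.

**Key disconnection.** In 7 an oxygen is re-inserted between the ring oxygen and C8', which leads to the 1,2-dioxine 5. The alternative cuts of the O–C8' bond (acid closure of a diol, rearrangement of a 5',6'-epoxide) pass through a C8' cation and give both epimers. The deletion route breaks no bond at C5' and replaces the C8'–O bond with inversion, so the cis ring follows from the trans dioxine. The forward reaction must be a clean SN2 displacement at a doubly allylic carbon under neutral conditions.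

**Endoperoxide to β-ionone.** Dioxine 5 is one enantiomer of racemate 4, the [4+2] adduct of singlet oxygen and trienoate 3, which is the olefination product of β-ionone 1 and phosphonoacetate 2. Both stereocentres and the ring are thus traced to a suprafacial cycloaddition on an achiral diene. The price is a resolution, asked of a chiral-amine Kornblum–DeLaMare reaction.

**Right salt to right furanoid ester.** Salt 27 comes from alcohol 25 and ester 24, as on the left.

**Trans ring.** The oxygen deletion gives only the cis ring and cannot serve here. The O–C8 bond of 24 is therefore cut back to the 5,6-epoxide 23, whose C5–O bond carries the C5 configuration into the furanoid. C8 is formed by capture of an allyl cation and is not controlled. This is accepted because the two C8 epimers are separable diastereomers at the 15-carbon ester stage and nothing else in the molecule is at risk there.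

**Epoxide construction.** Epoxy dienoate 23 is cut at C7=C8 into epoxy aldehyde 21 and the commercial five-carbon phosphonate 22. Aldehyde 21 comes from epoxy alcohol 20 and this from allylic alcohol 19 by titanium tartrate epoxidation. Peracid epoxidation of a 3-silyloxy triene would leave the facial choice to the substrate; the tartrate route puts it under reagent control, which fixes C5 relative to C3.

**Ring with C3.** Alcohol 19 comes from ester 18, made by carbonylation of enol triflate 17 (C6–C7 bond). Triflate 17 is the trapped conjugate-reduction enolate 16 of silyloxy enone 15, which comes from hydroxy enone 14 and this from prochiral ketoisophorone 13 by asymmetric transfer hydrogenation. The ligand antipode is freely chosen, which matters because the target needs the 3R furanoid series.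

## Roads not taken

Alternative 1: The cut is the C1–C6 bond of the carbocycle of the hydroxylated end, leading to butenolide A1 with an isopropenyl-terminated side chain. In the forward step a cobalt hydride from Co(salen)Cl (trivalent cobalt) and PhSiH3 transfers hydrogen to the isopropenyl group, the tertiary C1 radical adds 6-exo to C6, and hydrogen loss restores C6=C7, giving bicyclic lactone A2.
- Merits: one catalytic step builds the carbocycle and the quaternary C1; C3 and C5 are set beforehand on an open chain, so no resolution is needed.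
- Weak points: C8 is still a carbonyl in A2. The chain and the C8 stereocentre must be added afterwards through a lactol and an oxocarbenium ion at a doubly allylic carbon, under acid and with little facial bias, so the hardest stereocentre of the end group is left open. A1 itself needs a multistep asymmetric synthesis of a tertiary carbinol.
- Comparison: this road is better in absolute stereocontrol at C3 and C5 and needs no resolution. The chosen plan sets against it a key step that creates the C8' configuration stereospecifically, four steps from β-ionone.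

Alternative 2: The cut is the O–C8 bond, leading to allenol A3 in which C6=C7=C8 is an allene next to the C5 carbinol. Ph3PAuCl activated by AgOTf (monovalent gold, monovalent silver) makes the hydroxyl add 5-endo to C8 with axis-to-centre transfer, giving pivalate A4.
- Merits: the closure is stereospecific, mild and catalytic, and the allene axis can be chosen for the trans ring that the hydroxylated end requires, or for the cis ring.
- Weak points: A3 is a trisubstituted vinylidene-cyclohexane allene of defined axis beside a hindered tertiary carbinol. Its synthesis is long, and every leak in the axis appears at C8. Gold can also epimerise allenes and re-ionise the doubly allylic ether product.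
- Comparison: on the trans end this road controls C8, which the chosen route does not; there the chosen route separates C8 epimers after an acid rearrangement. The chosen plan sets against it a far shorter entry to the cis end from commodity materials, with stereochemistry that rests on a pericyclic reaction and an SN2 displacement.

Alternative 3: The cut is the O–C5 bond, leading to trans-7,8-oxirane A5. Cu(hfacac)2 (divalent copper) opens the C7–O bond and the oxygen re-bonds to C5, giving furanoid ester A6, which is identical with ester 24 of the chosen route.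
- Merits: the step is an atom-economic isomerisation, C8 keeps the oxirane configuration, and either ring diastereomer is in principle available from the matching oxirane.
- Weak points: the oxygen must form a quaternary C–O bond at the fully substituted, hindered C5, and the face of attack at C5 must be right relative to C3. Such ring expansions usually need hot conditions that the dienoate may not tolerate. A5 cannot be made by direct epoxidation, because C5=C6 is the more nucleophilic alkene.
- Comparison: this road would deliver 24 as a single C8 epimer and is superior to the chosen right-end sequence in that respect. The chosen plan sets against it a key step that runs at room temperature, leaves C5' untouched, and has direct precedent for both the cycloaddition and the phosphine deoxygenation.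

Key step: step 4

Assumption: the senses of the three reagent-controlled steps (amine in step 3, ligand in step 8, tartrate in step 13) are written as the usual empirical models predict or, for step 3, for definiteness; should the opposite antipode result, the mirror-image or pseudo-enantiomeric reagent is used and nothing else changes.

Step 1
Reactants: 1 β-ionone; 2 triethyl phosphonoacetate
Product: 3 ethyl (2E,4E)-3-methyl-5-(2,6,6-trimethylcyclohex-1-en-1-yl)penta-2,4-dienoate (ethyl β-ionylideneacetate)
Conditions: NaH, THF, 0 °C → 60 °C; chromatography to remove the (2Z) isomer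
Reagents that add atoms: none
Why: Horner–Wadsworth–Emmons olefination of a methyl ketone; the stabilised phosphonate anion gives mainly the (2E) trisubstituted enoate, and the minor (2Z) isomer is removed.

Step 2
Reactants: 3 ethyl β-ionylideneacetate
Product: 4 racemic ethyl (2E)-3-[(3R*,8aR*)-5,5,8a-trimethyl-3,5,6,7,8,8a-hexahydro-1,2-benzodioxin-3-yl]but-2-enoate (trans 5',8'-endoperoxide)
Conditions: O2, tetraphenylporphyrin (cat.), visible light, CH2Cl2, −20 °C
Reagents that add atoms: dioxygen, O=O
Why: Sensitised singlet oxygen [4+2] cycloaddition across the electron-rich s-cis diene C5'=C6'–C7'=C8', the dienoate part being deactivated by the ester. Suprafacial addition to the (7'E) diene places the C5' methyl and the C8' chain trans on the new 1,2-dioxine, and both stereocentres form as a racemate.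

Step 3
Reactants: 4 racemic trans endoperoxide
Product: 5 ethyl (2E)-3-[(3R,8aR)-5,5,8a-trimethyl-3,5,6,7,8,8a-hexahydro-1,2-benzodioxin-3-yl]but-2-enoate (the 5'R,8'R enantiomer)
Conditions: (DHQD)2PHAL (hydroquinidine 1,4-phthalazinediyl diether, 10 mol %), toluene, 0 °C, taken somewhat beyond half conversion; silica gel chromatography
Reagents that add atoms: none
Why: Kornblum–DeLaMare rearrangement run as a kinetic resolution: the chiral tertiary amine removes H-8' of the (3S,8aS) antipode faster and turns it into a polar γ-hydroxy enone. The unreacted (3R,8aR) enantiomer 5 is recovered and separated on silica.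

Step 4
Reactants: 5 (3R,8aR)-endoperoxide; 6 triphenylphosphine
Product: 7 ethyl (2E)-3-[(2S,7aR)-4,4,7a-trimethyl-2,4,5,6,7,7a-hexahydro-1-benzofuran-2-yl]but-2-enoate (cis furanoid ester, 5'R,8'S)
Conditions: PPh3 (1.05 equiv), CH2Cl2, 0 °C → rt, dark, argon
Reagents that add atoms: none
Why: Triphenylphosphine attacks the peroxide oxygen on C8', the less hindered one because the other is flanked by the quaternary C5' and its methyl, and inserts into the O–O bond; the resulting dialkoxyphosphorane opens to a betaine with the phosphonium oxygen on C8' and an alkoxide on C5'. The C5' alkoxide displaces triphenylphosphine oxide from C8' from the rear, which forms the O–C8' bond and contracts the 1,2-dioxine to the 2,5-dihydrofuran in a 5-exo-tet closure. The closest known reaction type is the tertiary phosphine deoxygenation of dialkyl peroxides to ethers and of 3,6-dihydro-1,2-dioxines to 2,5-dihydrofurans, which inverts one carbon. C5' keeps its C–O bond and configuration and C8' is inverted, so the trans dioxine (3R,8aR) gives the cis dihydrofuran (2S,7aR); the controlling elements are the two dioxine stereocentres, fixed by the suprafacial cycloaddition and the resolution. The step needs substitution at C8' in preference to SN2' attack at C6' (which would give the 5',6'-oxirane) and to ionisation. The fused, unbridged dioxine allows the collinear rear approach, C6' is fully substituted and shielded by the geminal methyls, and the ester-bearing C9'=C10' bond withdraws electron density from C8' and disfavours a cation. The neutral aprotic medium spares both the base-labile peroxide and the acid-labile doubly allylic ether.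

Step 5
Reactants: 7 cis furanoid ester
Product: 8 (2E)-3-[(2S,7aR)-4,4,7a-trimethyl-2,4,5,6,7,7a-hexahydro-1-benzofuran-2-yl]but-2-en-1-ol
Conditions: i-Bu2AlH (2.2 equiv), CH2Cl2, −78 °C; Rochelle salt work-up
Reagents that add atoms: none
Why: 1,2-Reduction of an α,β-unsaturated ester by i-Bu2AlH; the cold, non-basic conditions leave the doubly allylic ether and the acidic H-8' untouched.

Step 6
Reactants: 8 left allylic alcohol; 6 triphenylphosphine
Product: 10 {(2E)-3-[(2S,7aR)-4,4,7a-trimethyl-2,4,5,6,7,7a-hexahydro-1-benzofuran-2-yl]but-2-en-1-yl}triphenylphosphonium bromide, via allylic bromide 9 (not isolated)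
Conditions: CBr4, PPh3, CH2Cl2, 0 °C; then PPh3, rt; precipitation from Et2O
Reagents that add atoms: carbon tetrabromide, BrC(Br)(Br)Br
Why: Appel bromination of the primary allylic alcohol followed by SN2 quaternisation of triphenylphosphine; no acid is generated, which protects the ionisable C8' ether.

Step 7
Reactants: 10 left phosphonium bromide; 11 (2E,4E,6E)-2,7-dimethylocta-2,4,6-trienedial
Product: 12 (2E,4E,6E,8E,10E)-2,7-dimethyl-11-[(2S,7aR)-4,4,7a-trimethyl-2,4,5,6,7,7a-hexahydro-1-benzofuran-2-yl]dodeca-2,4,6,8,10-pentaenal
Conditions: 11 (2 equiv), NaOMe, CH2Cl2–MeOH, 0 °C → rt; then heptane, 80 °C, argon, dark; chromatography on Et3N-deactivated silica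
Reagents that add atoms: none
Why: Wittig olefination of a semistabilised allylic ylide with one formyl group of the symmetrical dialdehyde used in excess; the product polyenal is less electrophilic than 11, which limits double condensation. The Z/E mixture at the new C11'=C12' bond is equilibrated thermally to E.

Step 8
Reactants: 13 2,6,6-trimethylcyclohex-2-ene-1,4-dione (ketoisophorone)
Product: 14 (4R)-4-hydroxy-2,6,6-trimethylcyclohex-2-en-1-one
Conditions: RuCl[(R,R)-TsDPEN](p-cymene) (1 mol %), KOH (cat.), i-PrOH, rt
Reagents that add atoms: none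
Why: Noyori-type asymmetric transfer hydrogenation; only the carbonyl flanked by CH= and CH2 is accessible to the ruthenium hydride, and the (R,R) ligand is expected to give the (4R) alcohol, which becomes C3 of the target.

Step 9
Reactants: 14 (4R)-hydroxy enone
Product: 15 (4R)-4-{[tert-butyl(dimethyl)silyl]oxy}-2,6,6-trimethylcyclohex-2-en-1-one
Conditions: TBSCl, imidazole, DMF, rt
Reagents that add atoms: tert-butyldimethylsilyl chloride, CC(C)(C)[Si](C)(C)Cl
Why: Standard silylation of a secondary alcohol; the silyl ether survives hydride, palladium, titanium, catalytic acid and ylide chemistry until step 20.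

Step 10
Reactants: 15 silyloxy enone
Product: 17 (4S)-4-{[tert-butyl(dimethyl)silyl]oxy}-2,6,6-trimethylcyclohex-1-en-1-yl trifluoromethanesulfonate, via lithium enolate 16 (not isolated)
Conditions: LiBH(s-Bu)3, THF, −78 °C; then PhNTf2, −78 → 0 °C
Reagents that add atoms: N-phenylbis(trifluoromethanesulfonimide), FC(F)(F)S(=O)(=O)N(c1ccccc1)S(=O)(=O)C(F)(F)F
Why: Conjugate hydride addition of the bulky borohydride to the hindered enone gives the tetrasubstituted enolate regiospecifically, and O-sulfonylation traps it (reductive enol triflation). The stereocentre is untouched; its descriptor changes only because the priorities change.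

Step 11
Reactants: 17 enol triflate
Product: 18 methyl (4S)-4-{[tert-butyl(dimethyl)silyl]oxy}-2,6,6-trimethylcyclohex-1-ene-1-carboxylate
Conditions: Pd(OAc)2 (5 mol %), dppp (5 mol %), CO (1 atm), MeOH, Et3N, DMF, 70 °C
Reagents that add atoms: carbon monoxide, [C-]#[O+]; methanol, CO
Why: Palladium-catalysed alkoxycarbonylation of an alkenyl triflate (oxidative addition to zerovalent palladium, CO insertion, methanolysis) forms the C6–C7 bond at the hindered tetrasubstituted carbon.

Step 12
Reactants: 18 methyl ester
Product: 19 [(4S)-4-{[tert-butyl(dimethyl)silyl]oxy}-2,6,6-trimethylcyclohex-1-en-1-yl]methanol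
Conditions: i-Bu2AlH (2.2 equiv), CH2Cl2, −78 → 0 °C
Reagents that add atoms: none
Why: i-Bu2AlH reduction of the unsaturated ester gives the primary allylic alcohol that the titanium-directed epoxidation requires.

Step 13
Reactants: 19 allylic alcohol
Product: 20 [(1S,4R,6S)-4-{[tert-butyl(dimethyl)silyl]oxy}-2,2,6-trimethyl-7-oxabicyclo[4.1.0]heptan-1-yl]methanol (oxirane anti to the silyloxy group)
Conditions: Ti(OiPr)4, L-(+)-diethyl tartrate, t-BuOOH, 4 Å molecular sieves, CH2Cl2, −20 °C
Reagents that add atoms: tert-butyl hydroperoxide, CC(C)(C)OO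
Why: Sharpless asymmetric epoxidation; the titanium tartrate delivers oxygen to one face of the allylic alcohol under reagent control. L-(+)-tartrate is chosen to place the oxirane anti to the C3 silyloxy group, which sets C5 (S) and the transient C6 centre.

Step 14
Reactants: 20 epoxy alcohol
Product: 21 (1R,4R,6S)-4-{[tert-butyl(dimethyl)silyl]oxy}-2,2,6-trimethyl-7-oxabicyclo[4.1.0]heptane-1-carbaldehyde
Conditions: Dess–Martin periodinane, NaHCO3, CH2Cl2, 0 °C → rt
Reagents that add atoms: none
Why: Dess–Martin oxidation of the primary alcohol under buffered conditions; the α-carbon is quaternary, so nothing can epimerise, and the descriptor at that carbon changes only through the priorities.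

Step 15
Reactants: 21 epoxy aldehyde; 22 triethyl 3-methyl-4-phosphonocrotonate (ethyl (2E)-4-(diethoxyphosphoryl)-3-methylbut-2-enoate)
Product: 23 ethyl (2E,4E)-5-[(1R,4R,6S)-4-{[tert-butyl(dimethyl)silyl]oxy}-2,2,6-trimethyl-7-oxabicyclo[4.1.0]heptan-1-yl]-3-methylpenta-2,4-dienoate
Conditions: 22, NaH, THF, 0 °C; then 21, 0 °C → rt; chromatography to remove the (2Z) isomer
Reagents that add atoms: none
Why: Horner–Wadsworth–Emmons olefination with a vinylogous phosphonate forms the (7E) double bond and brings in C8 to C11 with the (9E) enoate predominating; the base does not touch the epoxide.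

Step 16
Reactants: 23 epoxy dienoate
Product: 24 ethyl (2E)-3-[(2S,6R,7aS)-6-{[tert-butyl(dimethyl)silyl]oxy}-4,4,7a-trimethyl-2,4,5,6,7,7a-hexahydro-1-benzofuran-2-yl]but-2-enoate (trans furanoid ester)
Conditions: (+)-10-camphorsulfonic acid (cat.), CH2Cl2, 0 °C; Et3N quench; separation of the C8 epimers on silica
Reagents that add atoms: none
Why: Acid-catalysed rearrangement of a 5,6-epoxide to a 5,8-furanoid: protonation opens the C6–O bond to an allyl cation over C6 to C8, and the oxygen on C5, whose configuration is untouched, closes onto C8. C8 forms on both faces, so the trans isomer 24 is separated from its C8 epimer, which can be resubjected to the acid.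

Step 17
Reactants: 24 trans furanoid ester
Product: 25 (2E)-3-[(2S,6R,7aS)-6-{[tert-butyl(dimethyl)silyl]oxy}-4,4,7a-trimethyl-2,4,5,6,7,7a-hexahydro-1-benzofuran-2-yl]but-2-en-1-ol
Conditions: i-Bu2AlH (2.2 equiv), CH2Cl2, −78 °C; Rochelle salt work-up
Reagents that add atoms: none
Why: 1,2-Reduction of the unsaturated ester as in step 5; silyl ether and doubly allylic ether are inert to the aluminium hydride at low temperature.

Step 18
Reactants: 25 right allylic alcohol; 6 triphenylphosphine
Product: 27 {(2E)-3-[(2S,6R,7aS)-6-{[tert-butyl(dimethyl)silyl]oxy}-4,4,7a-trimethyl-2,4,5,6,7,7a-hexahydro-1-benzofuran-2-yl]but-2-en-1-yl}triphenylphosphonium bromide, via allylic bromide 26 (not isolated)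
Conditions: CBr4, PPh3, CH2Cl2, 0 °C; then PPh3, rt; precipitation from Et2O
Reagents that add atoms: carbon tetrabromide, BrC(Br)(Br)Br
Why: Appel bromination and SN2 quaternisation as in step 6, under neutral conditions that leave the secondary silyl ether and the C8 ether alone.

Step 19
Reactants: 27 right phosphonium bromide; 12 25-carbon aldehyde
Product: 28 (3R,5S,8S,5'R,8'S)-3-{[tert-butyl(dimethyl)silyl]oxy}-5,8:5',8'-diepoxy-5,8,5',8'-tetrahydro-β,β-carotene (all-E)
Conditions: NaOMe, CH2Cl2–MeOH, 0 °C → rt; then EtOAc–heptane, reflux, argon, dark; chromatography on Et3N-deactivated silica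
Reagents that add atoms: none
Why: Wittig olefination of the allylic ylide with the polyenal forms C11=C12 and completes the heptaene; thermal equilibration converts the Z isomer of the new bond into the all-E compound. The basic medium leaves all five stereocentres untouched.

Step 20
Reactants: 28 silyl ether
Product: 29 (3R,5S,8S,5'R,8'S)-5,8:5',8'-diepoxy-5,8,5',8'-tetrahydro-β,β-caroten-3-ol (target)
Conditions: Bu4NF, THF, 0 °C → rt, dark, argon
Reagents that add atoms: none
Why: Fluoride cleavage of the silyl ether; the mildly basic, non-acidic conditions are harmless to the polyene and to the two doubly allylic ethers.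

**Compound list**

1 | β-ionone, (3E)-4-(2,6,6-trimethylcyclohex-1-en-1-yl)but-3-en-2-one | CC(=O)/C=C/C1=C(C)CCCC1(C)C | starting material
2 | triethyl phosphonoacetate | CCOC(=O)CP(=O)(OCC)OCC | starting material
3 | ethyl (2E,4E)-3-methyl-5-(2,6,6-trimethylcyclohex-1-en-1-yl)penta-2,4-dienoate | CCOC(=O)/C=C(\C)/C=C/C1=C(C)CCCC1(C)C | intermediate
4 | racemic ethyl (2E)-3-[(3R*,8aR*)-5,5,8a-trimethyl-3,5,6,7,8,8a-hexahydro-1,2-benzodioxin-3-yl]but-2-enoate (both enantiomers, methyl and chain trans) | CCOC(=O)/C=C(\C)[C@H]1C=C2C(C)(C)CCC[C@@]2(C)OO1.CCOC(=O)/C=C(\C)[C@@H]1C=C2C(C)(C)CCC[C@]2(C)OO1 | intermediate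
5 | ethyl (2E)-3-[(3R,8aR)-5,5,8a-trimethyl-3,5,6,7,8,8a-hexahydro-1,2-benzodioxin-3-yl]but-2-enoate | CCOC(=O)/C=C(\C)[C@H]1C=C2C(C)(C)CCC[C@@]2(C)OO1 | intermediate
6 | triphenylphosphine | c1ccc(cc1)P(c1ccccc1)c1ccccc1 | starting material
7 | ethyl (2E)-3-[(2S,7aR)-4,4,7a-trimethyl-2,4,5,6,7,7a-hexahydro-1-benzofuran-2-yl]but-2-enoate | CCOC(=O)/C=C(\C)[C@@H]1C=C2C(C)(C)CCC[C@@]2(C)O1 | intermediate
8 | (2E)-3-[(2S,7aR)-4,4,7a-trimethyl-2,4,5,6,7,7a-hexahydro-1-benzofuran-2-yl]but-2-en-1-ol | OC/C=C(\C)[C@@H]1C=C2C(C)(C)CCC[C@@]2(C)O1 | intermediate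
9 | (2S,7aR)-2-[(2E)-4-bromobut-2-en-2-yl]-4,4,7a-trimethyl-2,4,5,6,7,7a-hexahydro-1-benzofuran | BrC/C=C(\C)[C@@H]1C=C2C(C)(C)CCC[C@@]2(C)O1 | intermediate
10 | {(2E)-3-[(2S,7aR)-4,4,7a-trimethyl-2,4,5,6,7,7a-hexahydro-1-benzofuran-2-yl]but-2-en-1-yl}triphenylphosphonium bromide | [Br-].c1ccc(cc1)[P+](c1ccccc1)(c1ccccc1)C/C=C(\C)[C@@H]1C=C2C(C)(C)CCC[C@@]2(C)O1 | intermediate
11 | (2E,4E,6E)-2,7-dimethylocta-2,4,6-trienedial | O=C/C(C)=C/C=C/C=C(C)/C=O | starting material
12 | (2E,4E,6E,8E,10E)-2,7-dimethyl-11-[(2S,7aR)-4,4,7a-trimethyl-2,4,5,6,7,7a-hexahydro-1-benzofuran-2-yl]dodeca-2,4,6,8,10-pentaenal | O=C/C(C)=C/C=C/C=C(C)/C=C/C=C(\C)[C@@H]1C=C2C(C)(C)CCC[C@@]2(C)O1 | intermediate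
13 | 2,6,6-trimethylcyclohex-2-ene-1,4-dione (ketoisophorone) | CC1=CC(=O)CC(C)(C)C1=O | starting material
14 | (4R)-4-hydroxy-2,6,6-trimethylcyclohex-2-en-1-one | CC1=C[C@H](O)CC(C)(C)C1=O | intermediate
15 | (4R)-4-{[tert-butyl(dimethyl)silyl]oxy}-2,6,6-trimethylcyclohex-2-en-1-one | CC1=C[C@H](O[Si](C)(C)C(C)(C)C)CC(C)(C)C1=O | intermediate
16 | lithium (4S)-4-{[tert-butyl(dimethyl)silyl]oxy}-2,6,6-trimethylcyclohex-1-en-1-olate | [Li+].[O-]C1=C(C)C[C@H](O[Si](C)(C)C(C)(C)C)CC1(C)C | intermediate
17 | (4S)-4-{[tert-butyl(dimethyl)silyl]oxy}-2,6,6-trimethylcyclohex-1-en-1-yl trifluoromethanesulfonate | FC(F)(F)S(=O)(=O)OC1=C(C)C[C@H](O[Si](C)(C)C(C)(C)C)CC1(C)C | intermediate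
18 | methyl (4S)-4-{[tert-butyl(dimethyl)silyl]oxy}-2,6,6-trimethylcyclohex-1-ene-1-carboxylate | COC(=O)C1=C(C)C[C@H](O[Si](C)(C)C(C)(C)C)CC1(C)C | intermediate
19 | [(4S)-4-{[tert-butyl(dimethyl)silyl]oxy}-2,6,6-trimethylcyclohex-1-en-1-yl]methanol | OCC1=C(C)C[C@H](O[Si](C)(C)C(C)(C)C)CC1(C)C | intermediate
20 | [(1S,4R,6S)-4-{[tert-butyl(dimethyl)silyl]oxy}-2,2,6-trimethyl-7-oxabicyclo[4.1.0]heptan-1-yl]methanol | OC[C@]12O[C@@]1(C)C[C@H](O[Si](C)(C)C(C)(C)C)CC2(C)C | intermediate
21 | (1R,4R,6S)-4-{[tert-butyl(dimethyl)silyl]oxy}-2,2,6-trimethyl-7-oxabicyclo[4.1.0]heptane-1-carbaldehyde | O=C[C@]12O[C@@]1(C)C[C@H](O[Si](C)(C)C(C)(C)C)CC2(C)C | intermediate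
22 | triethyl 3-methyl-4-phosphonocrotonate, ethyl (2E)-4-(diethoxyphosphoryl)-3-methylbut-2-enoate (sold as an E/Z mixture, drawn E) | CCOC(=O)/C=C(\C)CP(=O)(OCC)OCC | starting material
23 | ethyl (2E,4E)-5-[(1R,4R,6S)-4-{[tert-butyl(dimethyl)silyl]oxy}-2,2,6-trimethyl-7-oxabicyclo[4.1.0]heptan-1-yl]-3-methylpenta-2,4-dienoate | CCOC(=O)/C=C(\C)/C=C/[C@]12O[C@@]1(C)C[C@H](O[Si](C)(C)C(C)(C)C)CC2(C)C | intermediate
24 | ethyl (2E)-3-[(2S,6R,7aS)-6-{[tert-butyl(dimethyl)silyl]oxy}-4,4,7a-trimethyl-2,4,5,6,7,7a-hexahydro-1-benzofuran-2-yl]but-2-enoate | CCOC(=O)/C=C(\C)[C@@H]1C=C2C(C)(C)C[C@@H](O[Si](C)(C)C(C)(C)C)C[C@]2(C)O1 | intermediate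
25 | (2E)-3-[(2S,6R,7aS)-6-{[tert-butyl(dimethyl)silyl]oxy}-4,4,7a-trimethyl-2,4,5,6,7,7a-hexahydro-1-benzofuran-2-yl]but-2-en-1-ol | OC/C=C(\C)[C@@H]1C=C2C(C)(C)C[C@@H](O[Si](C)(C)C(C)(C)C)C[C@]2(C)O1 | intermediate
26 | (2S,6R,7aS)-2-[(2E)-4-bromobut-2-en-2-yl]-6-{[tert-butyl(dimethyl)silyl]oxy}-4,4,7a-trimethyl-2,4,5,6,7,7a-hexahydro-1-benzofuran | BrC/C=C(\C)[C@@H]1C=C2C(C)(C)C[C@@H](O[Si](C)(C)C(C)(C)C)C[C@]2(C)O1 | intermediate
27 | {(2E)-3-[(2S,6R,7aS)-6-{[tert-butyl(dimethyl)silyl]oxy}-4,4,7a-trimethyl-2,4,5,6,7,7a-hexahydro-1-benzofuran-2-yl]but-2-en-1-yl}triphenylphosphonium bromide | [Br-].c1ccc(cc1)[P+](c1ccccc1)(c1ccccc1)C/C=C(\C)[C@@H]1C=C2C(C)(C)C[C@@H](O[Si](C)(C)C(C)(C)C)C[C@]2(C)O1 | intermediate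
28 | (3R,5S,8S,5'R,8'S)-3-{[tert-butyl(dimethyl)silyl]oxy}-5,8:5',8'-diepoxy-5,8,5',8'-tetrahydro-β,β-carotene | CC(/C=C/C=C(\C)[C@@H]1C=C2C(C)(C)CCC[C@@]2(C)O1)=C\C=C\C=C(C)\C=C\C=C(/C)[C@@H]1C=C2C(C)(C)C[C@@H](O[Si](C)(C)C(C)(C)C)C[C@]2(C)O1 | intermediate
29 | (3R,5S,8S,5'R,8'S)-5,8:5',8'-diepoxy-5,8,5',8'-tetrahydro-β,β-caroten-3-ol | CC(/C=C/C=C(\C)[C@@H]1C=C2C(C)(C)CCC[C@@]2(C)O1)=C\C=C\C=C(C)\C=C\C=C(/C)[C@@H]1C=C2C(C)(C)C[C@@H](O)C[C@]2(C)O1 | target

**Step count and risk**

Total: 20 steps. Longest linear sequence: 13 steps (13 to 29, steps 8 to 20). The left branch has 7 steps before the union and 9 to the target.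

Least certain steps:

Step 4 (key step). The closure may go partly by SN2' attack of the alkoxide at C6', or the doubly allylic C8'–O bond may ionise before displacement, which would erode the cis configuration. The fallback separates reduction from closure. It sets out from 5: thiourea in methanol reduces the O–O bond to the cis enediol ethyl (2E,4R)-4-hydroxy-5-[(1Z,2R)-2-hydroxy-2,6,6-trimethylcyclohexylidene]-3-methylpent-2-enoate F1. Mitsunobu cyclodehydration (PPh3, diisopropyl azodicarboxylate, THF, 0 °C) then activates the secondary allylic hydroxyl, and the tertiary hydroxyl displaces it with inversion. The route is rejoined at 7.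

Step 3. The rate difference between the enantiomers in the amine-mediated proton abstraction may be too small, so that enantiopure material is reached only at very high conversion. The fallback abandons the chemical resolution: racemic 4 is separated by preparative chromatography on a chiral stationary phase (amylose tris(3,5-dimethylphenylcarbamate)), which sets out from 4 and returns at 5. This fallback creates no new compound (F0).

Step 16. Capture of the allyl cation at C8 is not face-selective, and ionisation next to the electron-poor dienoate may be slow enough for silyl ether loss or skeletal rearrangement to compete. The fallback changes the substrate of the rearrangement. It sets out from 23: i-Bu2AlH reduction gives the epoxy dienol (2E,4E)-5-[(1R,4R,6S)-4-{[tert-butyl(dimethyl)silyl]oxy}-2,2,6-trimethyl-7-oxabicyclo[4.1.0]heptan-1-yl]-3-methylpenta-2,4-dien-1-ol F2, whose electron-richer diene should rearrange with pyridinium p-toluenesulfonate in CH2Cl2. After separation of the C8 epimers the route is rejoined at 25. This answers the slow ionisation but not the lack of face selectivity.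

Step 19. The Wittig reaction may give much Z isomer that equilibrates incompletely, and the conjugated ylide may open the dihydrofuran by vinylogous β-elimination of the C8 alkoxide. The fallback replaces the ylide by a phosphonate carbanion used at low temperature. It sets out from 25: bromide 26 is made as in step 18 and heated with triethyl phosphite (Michaelis–Arbuzov) to give diethyl {(2E)-3-[(2S,6R,7aS)-6-{[tert-butyl(dimethyl)silyl]oxy}-4,4,7a-trimethyl-2,4,5,6,7,7a-hexahydro-1-benzofuran-2-yl]but-2-en-1-yl}phosphonate F3. An E-selective Horner–Wadsworth–Emmons reaction with 12 (NaN(SiMe3)2, THF, −78 °C) rejoins the route at 28.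

Step 10. The borohydride may reduce the carbonyl group instead of adding in conjugate fashion, or the hindered enolate may be sulfonylated incompletely. The fallback separates the two events. It sets out from 15: hydrogenation (H2, Pd/C, EtOAc) gives (4S)-4-{[tert-butyl(dimethyl)silyl]oxy}-2,2,6-trimethylcyclohexan-1-one F4 as a mixture of C6 epimers, both of which converge. Regiospecific enolisation with KN(SiMe3)2 and trapping with PhNTf2 rejoins the route at 17.

Further compounds

F1 | step 4 | ethyl (2E,4R)-4-hydroxy-5-[(1Z,2R)-2-hydroxy-2,6,6-trimethylcyclohexylidene]-3-methylpent-2-enoate | CCOC(=O)/C=C(\C)[C@H](O)/C=C1\[C@](C)(O)CCCC1(C)C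
F0 | step 3 | none | none
F2 | step 16 | (2E,4E)-5-[(1R,4R,6S)-4-{[tert-butyl(dimethyl)silyl]oxy}-2,2,6-trimethyl-7-oxabicyclo[4.1.0]heptan-1-yl]-3-methylpenta-2,4-dien-1-ol | OC/C=C(\C)/C=C/[C@]12O[C@@]1(C)C[C@H](O[Si](C)(C)C(C)(C)C)CC2(C)C
F3 | step 19 | diethyl {(2E)-3-[(2S,6R,7aS)-6-{[tert-butyl(dimethyl)silyl]oxy}-4,4,7a-trimethyl-2,4,5,6,7,7a-hexahydro-1-benzofuran-2-yl]but-2-en-1-yl}phosphonate | CCOP(=O)(OCC)C/C=C(\C)[C@@H]1C=C2C(C)(C)C[C@@H](O[Si](C)(C)C(C)(C)C)C[C@]2(C)O1
F4 | step 10 | (4S)-4-{[tert-butyl(dimethyl)silyl]oxy}-2,2,6-trimethylcyclohexan-1-one (C6 epimers) | CC1C[C@H](O[Si](C)(C)C(C)(C)C)CC(C)(C)C1=O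
A1 | alternative 1 | (5S)-5-[(2R)-2-{[tert-butyl(dimethyl)silyl]oxy}-4-methylpent-4-en-1-yl]-5-methylfuran-2(5H)-one | O=C1C=C[C@](C)(C[C@H](O[Si](C)(C)C(C)(C)C)CC(C)=C)O1
A2 | alternative 1 | (6R,7aS)-6-{[tert-butyl(dimethyl)silyl]oxy}-4,4,7a-trimethyl-5,6,7,7a-tetrahydro-1-benzofuran-2(4H)-one | O=C1C=C2C(C)(C)C[C@@H](O[Si](C)(C)C(C)(C)C)C[C@]2(C)O1
A3 | alternative 2 | (2E)-5-[(2S,4R)-4-{[tert-butyl(dimethyl)silyl]oxy}-2-hydroxy-2,6,6-trimethylcyclohexylidene]-3-methylpenta-2,4-dien-1-yl 2,2-dimethylpropanoate, allene axis (M) | CC1(C)C[C@@H](O[Si](C)(C)C(C)(C)C)C[C@](C)(O)C1=[C@]=C([H])/C(C)=C/COC(=O)C(C)(C)C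
A4 | alternative 2 | (2E)-3-[(2S,6R,7aS)-6-{[tert-butyl(dimethyl)silyl]oxy}-4,4,7a-trimethyl-2,4,5,6,7,7a-hexahydro-1-benzofuran-2-yl]but-2-en-1-yl 2,2-dimethylpropanoate | CC(C)(C)C(=O)OC\C=C(/C)[C@@H]1C=C2C(C)(C)C[C@@H](O[Si](C)(C)C(C)(C)C)C[C@]2(C)O1
A5 | alternative 3 | ethyl (2E)-3-[(2R,3R)-3-[(4S)-4-{[tert-butyl(dimethyl)silyl]oxy}-2,6,6-trimethylcyclohex-1-en-1-yl]oxiran-2-yl]but-2-enoate | CCOC(=O)/C=C(\C)[C@H]1O[C@@H]1C2=C(C)C[C@H](O[Si](C)(C)C(C)(C)C)CC2(C)C
A6 | alternative 3 | ethyl (2E)-3-[(2S,6R,7aS)-6-{[tert-butyl(dimethyl)silyl]oxy}-4,4,7a-trimethyl-2,4,5,6,7,7a-hexahydro-1-benzofuran-2-yl]but-2-enoate | CCOC(=O)/C=C(\C)[C@@H]1C=C2C(C)(C)C[C@@H](O[Si](C)(C)C(C)(C)C)C[C@]2(C)O1
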